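| setting | alder | larch | flask |
|---|---|---|---|
| starting material | 0.034 M | 0.075 M | 0.050 M |
| remark | run made earlier | run made earlier |  |
| time |  |  | 50 h |

| run | time / h | intermediate A / % | starting material / % | target / % | side product A / % | intermediate C / % | side product B / % |
|---|---|---|---|---|---|---|---|
| alder | 6.00 | 17.0 | 55.8 | 2.5 | 1.4 | 4.7 | 8.0 |
| alder | 12.0 | 15.6 | 34.6 | 9.0 | 3.2 | 10.6 | 17.9 |
| alder | 20.0 | 10.8 | 21.0 | 15.1 | 5.5 | 15.5 | 20.9 |
| alder | 25.0 | 9.6 | 14.5 | 19.7 | 7.5 | 22.2 | 22.2 |
| alder | 30.0 | 6.9 | 11.8 | 21.4 | 10.4 | 24.0 | 26.0 |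
| alder | 40.0 | 4.1 | 6.5 | 22.9 | 9.0 | 24.6 | 27.3 |
| larch | 3.00 | 9.6 | 71.1 | 1.4 | 2.5 | 0.9 | 7.8 |
| larch | 5.00 | 17.1 | 55.7 | 4.5 | 0 | 4.6 | 12.9 |
| larch | 8.00 | 13.5 | 41.9 | 5.2 | 1.8 | 5.0 | 22.0 |
| larch | 15.0 | 11.0 | 23.2 | 12.3 | 6.9 | 10.6 | 35.5 |
| larch | 25.0 | 5.6 | 11.7 | 17.4 | 6.8 | 15.2 | 39.0 |
| larch | 40.0 | 3.1 | 6.3 | 21.6 | 9.3 | 18.5 | 40.4 |

(readings scatter by 1 percentage point)
1. the largest share of what was charged as starting material, at 50 h belongs to (side product B / side product A / target / starting material / intermediate A / intermediate C)
2. the largest share itself, whichever of these holds it, in percent of the starting material charged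

1. Time came first: I counted half-lives of the live pool, starting material plus intermediate A. In the alder run it fell from 31.8% at 20.0 h to 10.6% at 40.0 h, a half-life of 12.6 h.

2. Averaged over both runs, the pool read 10.0% at 40.0 h, so I expected 5.77% in the flask at 50 h.

3. I then defined the odds of side product B: the accumulated amount of side product B over the accumulated amounts of target, side product A and intermediate C together. At 40.0 h they read 0.483 in alder and 0.818 in larch, so the odds rose as c(starting material) to the power 0.665, the odds order.

4. At 0.050 M I reckoned the flask's odds at 0.624 for 40.0 h, which put side product B at 34.6% at that time.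

5. The weak link was holding the odds constant, since in larch they read 0.990 at 25.0 h, higher than later. So I gave the pool's last loss the late larch share, a rough reading of 0.123, and committed to 35.1%. That lead over intermediate C in alder, the highest other reading, exceeded the pool.

6. The forecast named side product B at 34%, below my figure, because the product “looks second order and competes with the first-order route”.

7. The flask gave side product B at 34.0%.

    starting material ⇌ intermediate A (K = 0.658, k = 0.0772 h⁻¹)
    starting material → intermediate B (k = 0.0309 h⁻¹)
    intermediate A ⇌ intermediate C (K = 19.9, k = 0.0663 h⁻¹)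
    intermediate B → side product A (k = 0.0519 h⁻¹)
    intermediate B → target (k = 0.116 h⁻¹)
    starting material + intermediate A → side product B (k = 2.82 L mol⁻¹ h⁻¹)

Moving the time from the alder run to the flask's left side product B at 27.1%, while moving the charge instead gave 33.5%. The flask's odds at 50.0 h came to 0.584, against my 0.624 reckoned for 40.0 h. The odds order 0.665 carried from the alder reading at 40.0 h to 0.12 M gives 1.12, and that neighbour flask stands at 1.13 at 50.0 h, with side product B at 50.4%.

The earlier runs and the new flask were generated by integration on assumed constants; noise was put on by code.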